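**Strategy.** Everything rests on disconnecting the C1–C6 bond of the 7-oxabicyclo[4.1.0]hept-3-en-2-one core, the bond shared by the oxirane and the cyclohexenone ring. It is formed by an intramolecular Darzens condensation: C1 is the chloromethyl carbon α to the C2 ketone, C6 an aldehyde carbon beside the C5 carbinol, so one operation closes the carbocycle and the epoxide and sets C1 and C6 from C5. The precursor is an open-chain 2-amido-enone with ClCH2C(=O) and CHO ends; its cis alkene and its C5 configuration come from a δ-lactone made by Achmatowicz dearomatisation of furfuryl alcohol. Hydrostannation and a Stille coupling then attach the trienamide arm.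

Key step: step 17

Remark: core atoms are numbered as in 7-oxabicyclo[4.1.0]hept-3-en-2-one (C1 and C6 epoxide carbons, C2 ketone, C3 amide-bearing carbon, C5 carbinol). Hydroxy ketone 26 is drawn open-chain although it should equilibrate with its six-membered hemiketal.

**Fragment A: dienamide 5**

Step 1
Reactants: 1 cyclohexanecarbaldehyde; 2 (triphenylphosphoranylidene)acetaldehyde
Product: 3 (2E)-3-cyclohexylprop-2-enal
Conditions: toluene, 80 °C
Reagents that add atoms: none
Why: Wittig olefination with the stabilised formyl ylide should give the (E)-enal.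

Step 2
Reactants: 3 (2E)-3-cyclohexylprop-2-enal; 4 diethyl (2-amino-2-oxoethyl)phosphonate
Product: 5 (2E,4E)-5-cyclohexylpenta-2,4-dienamide
Conditions: KOt-Bu, THF, 0 → 23 °C
Reagents that add atoms: none
Why: Horner–Wadsworth–Emmons olefination of the phosphonoacetamide anion is E-selective and leaves the existing double bond untouched.

**Fragment B: bromodienamide 12**

Step 3
Reactants: 6 glutaconaldehyde potassium salt
Product: 7 (2E,4E)-5-bromopenta-2,4-dienal
Conditions: PPh3, Br2, CH2Cl2, 0 °C; then 6, 0 → 23 °C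
Reagents that add atoms: bromine, BrBr
Why: O-phosphonium activation of the dienolate by Ph3PBr2 and bromide addition–elimination (vinylogous Appel-type halogenation) should give the all-trans bromodienal, the thermodynamically preferred isomer.

Step 4
Reactants: 7 (2E,4E)-5-bromopenta-2,4-dienal
Product: 8 (2E,4E)-5-bromopenta-2,4-dienoic acid
Conditions: NaClO2, NaH2PO4, 2-methylbut-2-ene, t-BuOH/H2O, 0 → 23 °C
Reagents that add atoms: sodium chlorite, [Na+].[O-]Cl=O
Why: Pinnick oxidation converts the aldehyde into the acid without touching the bromodiene, the alkene scavenger removing hypochlorous acid.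

Step 5
Reactants: 9 cyclopentane-1,3-dione
Product: 10 2-(hydroxyimino)cyclopentane-1,3-dione
Conditions: NaNO2, aq. HCl, 0 °C
Reagents that add atoms: sodium nitrite, [Na+].[O-]N=O
Why: Nitrosation of the doubly activated C2 methylene of the 1,3-dione gives the 2-oxime by tautomerisation of the nitroso compound.

Step 6
Reactants: 10 2-(hydroxyimino)cyclopentane-1,3-dione
Product: 11 2-amino-3-hydroxycyclopent-2-en-1-one hydrochloride
Conditions: H2 (1 atm), Pd/C, HCl, EtOH, 23 °C
Reagents that add atoms: hydrogen chloride, Cl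
Why: Catalytic hydrogenolysis of the oxime N–O bond in acid gives the amine, held as the hydrochloride of its enol form so that self-condensation is suppressed.

Step 7
Reactants: 8 (2E,4E)-5-bromopenta-2,4-dienoic acid; 11 2-amino-3-hydroxycyclopent-2-en-1-one hydrochloride
Product: 12 (2E,4E)-5-bromo-N-(2-hydroxy-5-oxocyclopent-1-en-1-yl)penta-2,4-dienamide
Conditions: EDC·HCl, HOBt (cat.), i-Pr2NEt, DMF, 0 → 23 °C
Reagents that add atoms: none
Why: Carbodiimide amide coupling should acylate the amine nitrogen (any enol ester transfers its acyl group to nitrogen) without changing the bromodiene geometry.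

**Main line**

Step 8
Reactants: 13 furfuryl alcohol
Product: 14 6-hydroxy-2H-pyran-3(6H)-one (racemic lactol)
Conditions: mCPBA, CH2Cl2, 0 °C
Reagents that add atoms: mCPBA, O=C(OO)c1cccc(Cl)c1
Why: Achmatowicz rearrangement (oxidative dearomatisation): furan epoxidation, opening to the cis-enedione and recyclisation through the hydroxymethyl group give the pyranone hemiacetal.

Step 9
Reactants: 14 6-hydroxy-2H-pyran-3(6H)-one
Product: 15 (2S)-5-oxo-5,6-dihydro-2H-pyran-2-yl 2-methylpropanoate
Conditions: (i-PrCO)2O, (S)-tetramisole (10 mol %), toluene, 0 °C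
Reagents that add atoms: isobutyric anhydride, CC(C)C(=O)OC(=O)C(C)C
Why: Dynamic kinetic asymmetric acylation, in which the lactol enantiomers interconvert by ring opening while the chiral acyl-transfer catalyst acylates one of them, should fix C2 as (S); the antipodal catalyst is taken if the sense proves opposite.

Step 10
Reactants: 15 (2S)-5-oxo-5,6-dihydro-2H-pyran-2-yl 2-methylpropanoate; 16 ethynyltrimethylsilane
Product: 19 (2S,5S)-5-[(trimethylsilyl)ethynyl]-5-[(trimethylsilyl)oxy]-5,6-dihydro-2H-pyran-2-yl 2-methylpropanoate, via lithium (trimethylsilyl)acetylide 17 (not isolated), via lithium tertiary alkoxide 18 (not isolated)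
Conditions: 16, n-BuLi, THF, −78 °C; then 15, −78 °C; then Me3SiCl, −78 → 0 °C
Reagents that add atoms: chlorotrimethylsilane, C[Si](C)(C)Cl
Why: 1,2-Addition of the lithium acetylide to the ketone should occur anti to the pseudoaxial anomeric acyloxy group, which sets the tertiary carbinol centre (future C5) with its oxygen cis to the ester, and the alkoxide is silylated in situ.

Step 11
Reactants: 19 (2S,5S)-5-[(trimethylsilyl)ethynyl]-5-[(trimethylsilyl)oxy]-5,6-dihydro-2H-pyran-2-yl 2-methylpropanoate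
Product: 20 (5S)-5-[(trimethylsilyl)ethynyl]-5-[(trimethylsilyl)oxy]-5,6-dihydro-2H-pyran-2-ol (mixture of anomers)
Conditions: i-Bu2AlH (2.2 equiv), CH2Cl2, −78 °C; aq. Rochelle salt
Reagents that add atoms: none
Why: Reductive cleavage of the anomeric ester frees the lactol while both silyl groups, which would not survive basic methanolysis, stay intact.

Step 12
Reactants: 20 (5S)-5-[(trimethylsilyl)ethynyl]-5-[(trimethylsilyl)oxy]-5,6-dihydro-2H-pyran-2-ol
Product: 21 (5S)-5-[(trimethylsilyl)ethynyl]-5-[(trimethylsilyl)oxy]-5,6-dihydro-2H-pyran-2-one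
Conditions: PhI(OAc)2, TEMPO (cat.), CH2Cl2, 23 °C
Reagents that add atoms: none
Why: Oxoammonium (TEMPO) oxidation of the lactol gives the α,β-unsaturated δ-lactone, a temporary ring that locks the future C3=C4 double bond as cis.

Step 13
Reactants: 21 (5S)-5-[(trimethylsilyl)ethynyl]-5-[(trimethylsilyl)oxy]-5,6-dihydro-2H-pyran-2-one
Product: 22 (5S)-3-iodo-5-[(trimethylsilyl)ethynyl]-5-[(trimethylsilyl)oxy]-5,6-dihydro-2H-pyran-2-one
Conditions: I2, pyridine, DMAP (cat.), CH2Cl2, 23 °C
Reagents that add atoms: iodine, II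
Why: α-Iodination of the enoate by the amine addition–iodination–elimination sequence (Baylis–Hillman-type mechanism) places iodine on the carbon that becomes C3.

Step 14
Reactants: 22 (5S)-3-iodo-5-[(trimethylsilyl)ethynyl]-5-[(trimethylsilyl)oxy]-5,6-dihydro-2H-pyran-2-one; 5 (2E,4E)-5-cyclohexylpenta-2,4-dienamide
Product: 23 (2E,4E)-5-cyclohexyl-N-{(5S)-2-oxo-5-[(trimethylsilyl)ethynyl]-5-[(trimethylsilyl)oxy]-5,6-dihydro-2H-pyran-3-yl}penta-2,4-dienamide
Conditions: CuI (10 mol %), N,N'-dimethylethylenediamine (20 mol %), K2CO3, toluene, 80 °C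
Reagents that add atoms: none
Why: Goldberg-type CuI/diamine-catalysed amidation of the vinyl iodide proceeds with retention and gives the 2-amido-enoate.

Step 15
Reactants: 23 (2E,4E)-5-cyclohexyl-N-{(5S)-2-oxo-5-[(trimethylsilyl)ethynyl]-5-[(trimethylsilyl)oxy]-5,6-dihydro-2H-pyran-3-yl}penta-2,4-dienamide; 24 chloroiodomethane
Product: 26 (2E,4E)-N-{(3E,5S)-1-chloro-6-hydroxy-2-oxo-5-[(trimethylsilyl)ethynyl]-5-[(trimethylsilyl)oxy]hex-3-en-3-yl}-5-cyclohexylpenta-2,4-dienamide, via chloromethyllithium 25 (not isolated)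
Conditions: 24, MeLi·LiBr (3 equiv), THF, −78 °C (carbenoid formed in the presence of 23); then AcOH
Reagents that add atoms: none
Why: Carbenoid homologation of a lactone, in which chloromethyllithium adds once to the carbonyl because the tetrahedral alkoxide is stable at −78 °C, releases the chloromethyl ketone and the primary alcohol on work-up.

Step 16
Reactants: 26 (2E,4E)-N-{(3E,5S)-1-chloro-6-hydroxy-2-oxo-5-[(trimethylsilyl)ethynyl]-5-[(trimethylsilyl)oxy]hex-3-en-3-yl}-5-cyclohexylpenta-2,4-dienamide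
Product: 27 (2E,4E)-N-{(3E,5S)-1-chloro-2,6-dioxo-5-[(trimethylsilyl)ethynyl]-5-[(trimethylsilyl)oxy]hex-3-en-3-yl}-5-cyclohexylpenta-2,4-dienamide
Conditions: Dess–Martin periodinane, NaHCO3, CH2Cl2, 0 → 23 °C
Reagents that add atoms: none
Why: Dess–Martin oxidation of the primary alcohol, drawn from the hemiketal–hydroxy ketone equilibrium, gives the aldehyde, whose α-carbon is quaternary so that no epimerisation is possible.

Step 17
Reactants: 27 (2E,4E)-N-{(3E,5S)-1-chloro-2,6-dioxo-5-[(trimethylsilyl)ethynyl]-5-[(trimethylsilyl)oxy]hex-3-en-3-yl}-5-cyclohexylpenta-2,4-dienamide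
Product: 29 (2E,4E)-5-cyclohexyl-N-[(1R,5S,6S)-5-ethynyl-5-hydroxy-2-oxo-7-oxabicyclo[4.1.0]hept-3-en-3-yl]penta-2,4-dienamide, via bis(trimethylsilyl) epoxy ketone 28 (not isolated)
Conditions: Cs2CO3, MeCN, 0 °C; then MeOH, 0 → 23 °C
Reagents that add atoms: none
Why: Intramolecular Darzens condensation: Cs2CO3 deprotonates the chloromethyl group (future C1, α to the C2 ketone), the enolate adds to the aldehyde carbon (future C6) to form the C1–C6 bond, and the chlorohydrin alkoxide displaces chloride. The closest known reaction type is the Darzens condensation of α-chloro ketones with aldehydes, here in its ring-closing form. The cyclohexenone closes by a 6-(enolendo)-exo-trig aldol addition, possible only because the lactone-derived alkene holds C2 and C5 cis, and the oxirane closes by a 3-exo-tet displacement, which also enforces the cis ring fusion. C6 is controlled by the existing C5 centre: polar Felkin–Anh addition with the C5–OSiMe3 bond anti to the forming bond, and ring closure from the trans-diaxial alkoxide/chloride conformer in which the slim alkynyl group, not the silyloxy group, is 1,3-diaxial to chlorine, should place the epoxide oxygen cis to the C5 oxygen, and C1 follows from the anti displacement. The step needs attack of the enolate carbon on the aldehyde to outrun O-alkylation by the chloromethyl ketone, which the silyl cap on the C5 oxygen, the non-chelating caesium counter-ion and the high electrophilicity of the aldehyde are meant to secure. Methanol then removes both trimethylsilyl groups in the same flask.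

Step 18
Reactants: 29 (2E,4E)-5-cyclohexyl-N-[(1R,5S,6S)-5-ethynyl-5-hydroxy-2-oxo-7-oxabicyclo[4.1.0]hept-3-en-3-yl]penta-2,4-dienamide
Product: 30 (2E,4E)-5-cyclohexyl-N-{(1R,5S,6S)-5-hydroxy-2-oxo-5-[(E)-2-(tributylstannyl)ethenyl]-7-oxabicyclo[4.1.0]hept-3-en-3-yl}penta-2,4-dienamide
Conditions: Bu3SnH (slow addition), Pd(PPh3)2Cl2 (3 mol %), THF, 0 °C
Reagents that add atoms: tributyltin hydride, CCCC[SnH](CCCC)CCCC
Why: Pd-catalysed syn-hydrostannation of the terminal alkyne should place tin at the terminus, away from the tertiary carbinol, and give the (E)-vinylstannane faster than any reduction of the enone.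

Step 19
Reactants: 30 (2E,4E)-5-cyclohexyl-N-{(1R,5S,6S)-5-hydroxy-2-oxo-5-[(E)-2-(tributylstannyl)ethenyl]-7-oxabicyclo[4.1.0]hept-3-en-3-yl}penta-2,4-dienamide; 12 (2E,4E)-5-bromo-N-(2-hydroxy-5-oxocyclopent-1-en-1-yl)penta-2,4-dienamide
Product: 31 (2E,4E)-5-cyclohexyl-N-[(1R,5R,6S)-5-hydroxy-5-[(1E,3E,5E)-7-[(2-hydroxy-5-oxocyclopent-1-en-1-yl)amino]-7-oxohepta-1,3,5-trien-1-yl]-2-oxo-7-oxabicyclo[4.1.0]hept-3-en-3-yl]penta-2,4-dienamide (target)
Conditions: PdCl2(MeCN)2 (10 mol %), DMF, 23 °C, dark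
Reagents that add atoms: none
Why: Stille coupling of the (E)-vinylstannane with the (E,E)-bromodiene proceeds with retention at both partners and completes the (E,E,E)-triene under neutral conditions that the epoxyquinol and the acidic aminocyclopentenone tolerate.

**Compound list**

1 | cyclohexanecarbaldehyde | O=CC1CCCCC1 | starting material
2 | (triphenylphosphoranylidene)acetaldehyde | O=CC=P(c1ccccc1)(c1ccccc1)c1ccccc1 | starting material
3 | (2E)-3-cyclohexylprop-2-enal | O=C/C=C/C1CCCCC1 | intermediate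
4 | diethyl (2-amino-2-oxoethyl)phosphonate | CCOP(=O)(CC(N)=O)OCC | starting material
5 | (2E,4E)-5-cyclohexylpenta-2,4-dienamide | NC(=O)/C=C/C=C/C1CCCCC1 | intermediate
6 | glutaconaldehyde potassium salt, potassium (1E,3E)-5-oxopenta-1,3-dien-1-olate | [K+].[O-]/C=C/C=C/C=O | starting material
7 | (2E,4E)-5-bromopenta-2,4-dienal | O=C/C=C/C=C/Br | intermediate
8 | (2E,4E)-5-bromopenta-2,4-dienoic acid | OC(=O)/C=C/C=C/Br | intermediate
9 | cyclopentane-1,3-dione | O=C1CCC(=O)C1 | starting material
10 | 2-(hydroxyimino)cyclopentane-1,3-dione | O=C1CCC(=O)C1=NO | intermediate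
11 | 2-amino-3-hydroxycyclopent-2-en-1-one hydrochloride | NC1=C(O)CCC1=O.Cl | intermediate
12 | (2E,4E)-5-bromo-N-(2-hydroxy-5-oxocyclopent-1-en-1-yl)penta-2,4-dienamide | O=C(/C=C/C=C/Br)NC1=C(O)CCC1=O | intermediate
13 | furfuryl alcohol (furan-2-ylmethanol) | OCc1ccco1 | starting material
14 | 6-hydroxy-2H-pyran-3(6H)-one, racemic lactol | O=C1COC(O)C=C1 | intermediate
15 | (2S)-5-oxo-5,6-dihydro-2H-pyran-2-yl 2-methylpropanoate | CC(C)C(=O)O[C@H]1C=CC(=O)CO1 | intermediate
16 | ethynyltrimethylsilane | C#C[Si](C)(C)C | starting material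
17 | lithium (trimethylsilyl)acetylide | [Li]C#C[Si](C)(C)C | intermediate
18 | lithium alkoxide of (2S,5S)-5-hydroxy-5-[(trimethylsilyl)ethynyl]-5,6-dihydro-2H-pyran-2-yl 2-methylpropanoate | CC(C)C(=O)O[C@H]1C=C[C@]([O-])(C#C[Si](C)(C)C)CO1.[Li+] | intermediate
19 | (2S,5S)-5-[(trimethylsilyl)ethynyl]-5-[(trimethylsilyl)oxy]-5,6-dihydro-2H-pyran-2-yl 2-methylpropanoate | CC(C)C(=O)O[C@H]1C=C[C@](O[Si](C)(C)C)(C#C[Si](C)(C)C)CO1 | intermediate
20 | (5S)-5-[(trimethylsilyl)ethynyl]-5-[(trimethylsilyl)oxy]-5,6-dihydro-2H-pyran-2-ol, mixture of anomers | OC1C=C[C@](O[Si](C)(C)C)(C#C[Si](C)(C)C)CO1 | intermediate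
21 | (5S)-5-[(trimethylsilyl)ethynyl]-5-[(trimethylsilyl)oxy]-5,6-dihydro-2H-pyran-2-one | O=C1C=C[C@](O[Si](C)(C)C)(C#C[Si](C)(C)C)CO1 | intermediate
22 | (5S)-3-iodo-5-[(trimethylsilyl)ethynyl]-5-[(trimethylsilyl)oxy]-5,6-dihydro-2H-pyran-2-one | O=C1C(I)=C[C@](O[Si](C)(C)C)(C#C[Si](C)(C)C)CO1 | intermediate
23 | (2E,4E)-5-cyclohexyl-N-{(5S)-2-oxo-5-[(trimethylsilyl)ethynyl]-5-[(trimethylsilyl)oxy]-5,6-dihydro-2H-pyran-3-yl}penta-2,4-dienamide | O=C(/C=C/C=C/C1CCCCC1)NC1=C[C@](O[Si](C)(C)C)(C#C[Si](C)(C)C)COC1=O | intermediate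
24 | chloroiodomethane | ClCI | starting material
25 | chloromethyllithium | [Li]CCl | intermediate
26 | (2E,4E)-N-{(3E,5S)-1-chloro-6-hydroxy-2-oxo-5-[(trimethylsilyl)ethynyl]-5-[(trimethylsilyl)oxy]hex-3-en-3-yl}-5-cyclohexylpenta-2,4-dienamide | O=C(/C=C/C=C/C1CCCCC1)N/C(C(=O)CCl)=C/[C@](O[Si](C)(C)C)(C#C[Si](C)(C)C)CO | intermediate
27 | (2E,4E)-N-{(3E,5S)-1-chloro-2,6-dioxo-5-[(trimethylsilyl)ethynyl]-5-[(trimethylsilyl)oxy]hex-3-en-3-yl}-5-cyclohexylpenta-2,4-dienamide | O=C(/C=C/C=C/C1CCCCC1)N/C(C(=O)CCl)=C/[C@](O[Si](C)(C)C)(C#C[Si](C)(C)C)C=O | intermediate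
28 | (2E,4E)-5-cyclohexyl-N-{(1R,5S,6S)-2-oxo-5-[(trimethylsilyl)ethynyl]-5-[(trimethylsilyl)oxy]-7-oxabicyclo[4.1.0]hept-3-en-3-yl}penta-2,4-dienamide | O=C(/C=C/C=C/C1CCCCC1)NC1=C[C@](O[Si](C)(C)C)(C#C[Si](C)(C)C)[C@H]2O[C@H]2C1=O | intermediate
29 | (2E,4E)-5-cyclohexyl-N-[(1R,5S,6S)-5-ethynyl-5-hydroxy-2-oxo-7-oxabicyclo[4.1.0]hept-3-en-3-yl]penta-2,4-dienamide | O=C(/C=C/C=C/C1CCCCC1)NC1=C[C@](O)(C#C)[C@H]2O[C@H]2C1=O | intermediate
30 | (2E,4E)-5-cyclohexyl-N-{(1R,5S,6S)-5-hydroxy-2-oxo-5-[(E)-2-(tributylstannyl)ethenyl]-7-oxabicyclo[4.1.0]hept-3-en-3-yl}penta-2,4-dienamide | O=C(/C=C/C=C/C1CCCCC1)NC1=C[C@](O)(/C=C/[Sn](CCCC)(CCCC)CCCC)[C@H]2O[C@H]2C1=O | intermediate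
31 | (2E,4E)-5-cyclohexyl-N-[(1R,5R,6S)-5-hydroxy-5-[(1E,3E,5E)-7-[(2-hydroxy-5-oxocyclopent-1-en-1-yl)amino]-7-oxohepta-1,3,5-trien-1-yl]-2-oxo-7-oxabicyclo[4.1.0]hept-3-en-3-yl]penta-2,4-dienamide | O=C(/C=C/C=C/C1CCCCC1)NC1=C[C@](O)(/C=C/C=C/C=C/C(=O)NC2=C(O)CCC2=O)[C@H]2O[C@H]2C1=O | target

**Step count and risks**

Total step count: 19. Longest linear sequence: 12 steps (steps 8 to 19, from furfuryl alcohol 13 to 31).

Steps most likely to fail:

Step 17 (ring-closing Darzens condensation). The aldol addition may show poor facial selectivity at the aldehyde, so that the epoxide forms trans to the C5 oxygen, or the amide oxygen may be alkylated by the chloromethyl ketone before the enolate reacts. Fallback: the same C1–C6 bond is closed through a sulfur ylide instead of a chloro enolate. Setting out from 27, tetrahydrothiophene (NaI cat., acetone, 23 °C) would give the ketone-stabilised tetrahydrothiophenium chloride F1. K2CO3 in CH2Cl2 then forms the ylide, which adds reversibly to the aldehyde, so that only the ring-closing displacement of the bulky sulfonium group, with the slim alkynyl group 1,3-diaxial to it, selects the diastereomer (Corey–Chaykovsky-type epoxidation with a stabilised sulfonium ylide). This comes back to the route at 28, which is desilylated to 29 as before.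

Step 18 (hydrostannation). Tin may add at the internal alkyne carbon, and the tin hydride may reduce the enone or open the epoxy ketone. Fallback: a tin-free end game. Setting out from 29, semi-hydrogenation (H2, Pd/CaCO3/Pb(OAc)2, quinoline, EtOAc) would give the vinyl carbinol (2E,4E)-5-cyclohexyl-N-[(1R,5R,6S)-5-ethenyl-5-hydroxy-2-oxo-7-oxabicyclo[4.1.0]hept-3-en-3-yl]penta-2,4-dienamide F2. A Heck reaction of this tertiary allylic alcohol with bromodiene 12 (Pd(OAc)2, Bu4NCl, NaHCO3, DMF, 40 °C) would form the (E,E,E)-triene directly, coming back to the route at 31.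

Step 15 (carbenoid homologation). The carbenoid may decompose before it adds to the lactone, whose carbonyl is deactivated once the amide N–H is deprotonated, or the adduct may collapse and take up a second equivalent. Fallback: from 23, dimethylsulfoxonium methylide (Me3S(O)I, KOt-Bu, THF, 23 °C) would open the lactone to the stable β-keto dimethylsulfoxonium ylide F3. LiCl with MsOH in THF at 0 °C would then replace the sulfoxonium group by chloride, coming back to the route at 26.

Further compounds
F1 | step 17 | 1-{(3E,5S)-3-[(2E,4E)-5-cyclohexylpenta-2,4-dienamido]-2,6-dioxo-5-[(trimethylsilyl)ethynyl]-5-[(trimethylsilyl)oxy]hex-3-en-1-yl}tetrahydrothiophenium chloride | O=C(/C=C/C=C/C1CCCCC1)N/C(C(=O)C[S+]1CCCC1)=C/[C@](O[Si](C)(C)C)(C#C[Si](C)(C)C)C=O.[Cl-]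
F2 | step 18 | (2E,4E)-5-cyclohexyl-N-[(1R,5R,6S)-5-ethenyl-5-hydroxy-2-oxo-7-oxabicyclo[4.1.0]hept-3-en-3-yl]penta-2,4-dienamide | O=C(/C=C/C=C/C1CCCCC1)NC1=C[C@](O)(C=C)[C@H]2O[C@H]2C1=O
F3 | step 15 | (2E,4E)-5-cyclohexyl-N-{(3E,5S)-1-[dimethyl(oxo)-λ6-sulfanylidene]-6-hydroxy-2-oxo-5-[(trimethylsilyl)ethynyl]-5-[(trimethylsilyl)oxy]hex-3-en-3-yl}penta-2,4-dienamide | O=C(/C=C/C=C/C1CCCCC1)N/C(C(=O)C=S(C)(C)=O)=C/[C@](O[Si](C)(C)C)(C#C[Si](C)(C)C)CO
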